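**Strategy**

Everything rests on forming the bond between C8 of the coumarin benzene ring and the carbinol carbon C1′. An 8-titanated 7-methoxycoumarin (from the 8-iodide) adds to (S)-3,3-dimethyloxirane-2-carbaldehyde under Felkin–Anh control, and the titanium alkoxide thus formed opens its own oxirane to the isopropenyl carbinol. One operation therefore joins both fragments, sets C1′ anti to O2′ and unmasks the C2′–OH/C3′-isopropenyl unit. The step exploits C8, flanked by O7 and the pyranone oxygen O1 (selective iodination, fast I/Mg exchange), and the anti 1′,2′-dioxygen pattern beside an isopropenyl group, which is the retron of an α,β-epoxy aldehyde. Site-selective acylation of the less hindered O2′ completes the synthesis.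

Key step: step 5

Remark: the side-chain carbons are called C1′ (carbinol carbon on C8), C2′ (acyloxy carbon) and C3′ (isopropenyl carbon); read from the SMILES, the target is (1′R,2′S), the anti (erythro) arrangement of O1′ and O2′.

**Route**

Step 1
Reactants: 1 umbelliferone (7-hydroxy-2H-chromen-2-one)
Product: 2 7-hydroxy-8-iodo-2H-chromen-2-one
Conditions: I2 (1.0 equiv), KI, 20% aq. NH3, 0 °C → rt; then dil. HCl to pH 3
Reagents that add atoms: iodine, II
Why: Electrophilic aromatic iodination of the ammonium phenolate; C8, ortho to O7 and flanked by the ring oxygen O1, is the most nucleophilic ring position, and a limiting amount of iodine should keep 6-iodination and di-iodination low.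

Step 2
Reactants: 2 7-hydroxy-8-iodo-2H-chromen-2-one
Product: 3 8-iodo-7-methoxy-2H-chromen-2-one
Conditions: MeI, K2CO3, acetone, reflux
Reagents that add atoms: iodomethane, CI
Why: Williamson O-methylation of the acidic coumarin phenol; no other nucleophilic site is present.

Step 3
Reactants: 4 prenol (3-methylbut-2-en-1-ol)
Product: 5 (R)-(3,3-dimethyloxiran-2-yl)methanol
Conditions: Ti(OiPr)4 (cat.), D-(−)-diethyl tartrate (cat.), anhydrous t-BuOOH, 4 Å MS, CH2Cl2, −20 °C; non-aqueous work-up, distillation
Reagents that add atoms: tert-butyl hydroperoxide, CC(C)(C)OO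
Why: Sharpless asymmetric epoxidation; the D-(−)-tartrate complex delivers oxygen to the face of the allylic alcohol opposite to the one that gives (2S) oxiranes with L-(+)-tartrate, so the (2R) oxirane is expected.

Step 4
Reactants: 5 (R)-(3,3-dimethyloxiran-2-yl)methanol
Product: 6 (S)-3,3-dimethyloxirane-2-carbaldehyde
Conditions: TEMPO (cat.), PhI(OAc)2, CH2Cl2, 0 °C → rt; short-path distillation, used at once as a THF solution
Reagents that add atoms: none
Why: TEMPO/oxoammonium oxidation of a primary alcohol to the aldehyde under near-neutral conditions; the oxirane carbon is not epimerisable here, and the change of descriptor from R to S is only a change of CIP priorities.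

Step 5
Reactants: 3 8-iodo-7-methoxy-2H-chromen-2-one; 6 (S)-3,3-dimethyloxirane-2-carbaldehyde
Product: 11 8-[(1R,2S)-1,2-dihydroxy-3-methylbut-3-en-1-yl]-7-methoxy-2H-chromen-2-one, via arylmagnesium chloride 7 (not isolated), via aryltitanium triisopropoxide 8 (not isolated), via titanium epoxy alkoxide 9 (not isolated), via titanium diolate 10 (not isolated)
Conditions: iPrMgCl·LiCl, THF, −40 °C; ClTi(OiPr)3, −40 °C; 6, −40 → 0 °C; solvent exchange to CH2Cl2, 25–40 °C; aq. Rochelle salt
Reagents that add atoms: none
Why: I/Mg exchange at C8 (the iodide lies between O7 and O1, so exchange at −40 °C should outrun attack on the lactone) and transmetalation give the mild aryltitanium 8, which adds to the formyl group of 6 as in the known additions of organotitanium and Grignard reagents to α,β-epoxy aldehydes. No ring of the target is closed; the temporary oxirane is opened. C1′ is set by substrate control: in the Felkin–Anh (Cornforth) transition state the oxirane C–O bond is anti to the incoming aryl group, an arrangement reinforced by the non-chelating Ti(OiPr)3 centre and by the oxirane methyl group cis to the formyl group, and this should give the (1′R) carbinol anti to O2′, while C2′ is carried over from 6 because its C–O bond is never broken. On warming in CH2Cl2 the titanium on O1′ in 9 coordinates the oxirane oxygen, the tertiary C3′–O bond ionises and an isopropoxide ligand removes a methyl proton to give diolate 10, which is the known Ti(OiPr)4-mediated rearrangement of 3,3-disubstituted 2,3-epoxy alcohols to 3-ene-1,2-diols. The step needs aldehyde-over-lactone chemoselectivity (secured by the weakly basic aryltitanium), anti facial selectivity (secured as described) and elimination instead of nucleophilic opening at C3′ (favoured because C3′ is tertiary and carries only methyl protons, and because THF and the halide salts are removed before warming).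

Step 6
Reactants: 11 8-[(1R,2S)-1,2-dihydroxy-3-methylbut-3-en-1-yl]-7-methoxy-2H-chromen-2-one
Product: 12 (1R,2S)-1-hydroxy-1-(7-methoxy-2-oxo-2H-chromen-8-yl)-3-methylbut-3-en-2-yl 3-methylbutanoate
Conditions: isovaleric anhydride (1.05 equiv), Et3N, DMAP (5 mol%), CH2Cl2, −40 → −10 °C
Reagents that add atoms: isovaleric anhydride, CC(C)CC(=O)OC(=O)CC(C)C
Why: DMAP-catalysed acyl transfer (Steglich-type acylation) under kinetic control; O1′–H is benzylic and shielded by the two ortho oxygens (O7 methyl ether and O1) of the aryl ring, so the allylic O2′–H should react first, and low temperature with limiting anhydride suppresses diacylation and acyl migration.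

**Compound list**

1 | umbelliferone (7-hydroxy-2H-chromen-2-one) | Oc1ccc2ccc(=O)oc2c1 | starting material
2 | 7-hydroxy-8-iodo-2H-chromen-2-one | Oc1ccc2ccc(=O)oc2c1I | intermediate
3 | 8-iodo-7-methoxy-2H-chromen-2-one | COc1ccc2ccc(=O)oc2c1I | intermediate
4 | prenol (3-methylbut-2-en-1-ol) | CC(C)=CCO | starting material
5 | (R)-(3,3-dimethyloxiran-2-yl)methanol | CC1(C)[C@H](O1)CO | intermediate
6 | (S)-3,3-dimethyloxirane-2-carbaldehyde | CC1(C)[C@H](O1)C=O | intermediate
7 | (7-methoxy-2-oxo-2H-chromen-8-yl)magnesium chloride (LiCl complex) | COc1ccc2ccc(=O)oc2c1[Mg]Cl | intermediate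
8 | (7-methoxy-2-oxo-2H-chromen-8-yl)titanium triisopropoxide | COc1ccc2ccc(=O)oc2c1[Ti](OC(C)C)(OC(C)C)OC(C)C | intermediate
9 | titanium triisopropoxide alkoxide of 8-[(R)-[(2R)-3,3-dimethyloxiran-2-yl](hydroxy)methyl]-7-methoxy-2H-chromen-2-one | CC3(C)[C@H](O3)[C@H](O[Ti](OC(C)C)(OC(C)C)OC(C)C)c1c(OC)ccc2ccc(=O)oc12 | intermediate
10 | titanium diisopropoxide (1R,2S)-diolate of 11 (2,2-diisopropoxy-1,3,2-dioxatitanolane) | C=C(C)[C@H](O4)[C@H](O[Ti]4(OC(C)C)OC(C)C)c1c(OC)ccc2ccc(=O)oc12 | intermediate
11 | 8-[(1R,2S)-1,2-dihydroxy-3-methylbut-3-en-1-yl]-7-methoxy-2H-chromen-2-one | C=C(C)[C@H](O)[C@H](O)c1c(OC)ccc2ccc(=O)oc12 | intermediate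
12 | (1R,2S)-1-hydroxy-1-(7-methoxy-2-oxo-2H-chromen-8-yl)-3-methylbut-3-en-2-yl 3-methylbutanoate | C=C(C)[C@H](OC(=O)CC(C)C)[C@H](O)c1c(OC)ccc2ccc(=O)oc12 | target

**Summary**

Total step count: 6. Longest linear sequence: 4 steps (1 → 2 → 5 → 6, or 3 → 4 → 5 → 6).

**Steps most likely to fail**

1. Step 5. Three processes may interfere: attack of the exchange reagent or the arylmagnesium on the lactone, erosion of the anti facial selectivity, and opening of the oxirane at C3′ by chloride or isopropoxide in place of elimination. The fallback sets out from 3 and 6 and forms the same C8–C1′ bond by a Nozaki–Hiyama–Kishi coupling (CrCl2, cat. NiCl2, DMF, rt), which needs no preformed organometal and no base. It should give 8-[(R)-[(2R)-3,3-dimethyloxiran-2-yl](hydroxy)methyl]-7-methoxy-2H-chromen-2-one F1, which is isolated. The oxirane is then opened in a separate, salt-free operation with TMSOTf and 2,6-lutidine in toluene at −78 °C followed by DBU, an E1-type opening at the tertiary carbon and proton loss from a methyl group, to give 7-methoxy-8-[(1R,2S)-3-methyl-1,2-bis(trimethylsilyloxy)but-3-en-1-yl]-2H-chromen-2-one F2. Citric acid in methanol cleaves both silyl ethers and the route is rejoined at 11.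

2. Step 6. Acylation may also take place at O1′, go on to the diester, or be followed by O2′ → O1′ acyl migration under the basic conditions. The fallback sets out from 11, which is condensed with Bu2SnO (toluene, reflux, removal of water) to the tin acetal 8-[(4R,5S)-2,2-dibutyl-5-(prop-1-en-2-yl)-1,3,2-dioxastannolan-4-yl]-7-methoxy-2H-chromen-2-one F3. In such stannylene acetals the less hindered oxygen is the activated one, so isovaleryl chloride (1.0 equiv, CH2Cl2, 0 °C) should acylate O2′ without added base, and aqueous work-up returns to the route at 12.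

3. Step 3. The small, water-miscible epoxy alcohol may be lost during removal of titanium and tartrate, and the enantiomeric purity reached by the catalyst alone may be insufficient for the C2′ centre. The fallback sets out from 4: the epoxidation is followed in the same flask by acylation with 4-nitrobenzoyl chloride and Et3N, so that the product is captured as the crystalline ester [(2R)-3,3-dimethyloxiran-2-yl]methyl 4-nitrobenzoate F4. This ester is recrystallised to raise the enantiomeric purity. Transesterification with catalytic NaOMe in methanol and non-aqueous removal of the methyl ester rejoin the route at 5.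

**Further compounds**

F1 | step 5 | 8-[(R)-[(2R)-3,3-dimethyloxiran-2-yl](hydroxy)methyl]-7-methoxy-2H-chromen-2-one | CC3(C)[C@H](O3)[C@H](O)c1c(OC)ccc2ccc(=O)oc12
F2 | step 5 | 7-methoxy-8-[(1R,2S)-3-methyl-1,2-bis(trimethylsilyloxy)but-3-en-1-yl]-2H-chromen-2-one | C=C(C)[C@H](O[Si](C)(C)C)[C@H](O[Si](C)(C)C)c1c(OC)ccc2ccc(=O)oc12
F3 | step 6 | 8-[(4R,5S)-2,2-dibutyl-5-(prop-1-en-2-yl)-1,3,2-dioxastannolan-4-yl]-7-methoxy-2H-chromen-2-one | C=C(C)[C@H](O4)[C@H](O[Sn]4(CCCC)CCCC)c1c(OC)ccc2ccc(=O)oc12
F4 | step 3 | [(2R)-3,3-dimethyloxiran-2-yl]methyl 4-nitrobenzoate | CC1(C)[C@H](O1)COC(=O)c2ccc(cc2)[N+](=O)[O-]
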